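Ring A is closed last, across C4–C5, onto a ring B cyclohexenone that already carries C9, C10 and the whole side chain (from an enantioselective Diels–Alder reaction of 8-oxogeranyl acetate). The key step, a cobalt-hydride hydrogen-atom-transfer cycloisomerisation, makes the tertiary C4 radical from a 1,1-disubstituted alkene, adds it 6-exo to the enone β-carbon C5 and returns H5 to cobalt. One operation thus closes ring A, creates the gem-dimethyl quaternary C4 next to the ring-fusion carbon C5 (the feature exploited) and restores a 5-en-7-one, whose dissolving-metal reduction then sets the trans fusion. The precursor is a monocyclic cyclohexenone with a (Z)-4-methylpenta-1,4-dienyl chain on C10.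

Key step: step 5

Assumption: labdane numbering (C1–C20) is used for all ring positions; salen = N,N′-bis(3,5-di-tert-butylsalicylidene)cyclohexane-1,2-diaminate; in step 2 whichever hand of the catalyst furnishes the drawn enantiomer is taken.

Step 1
Reactants: 1 geranyl acetate
Product: 3 (2E,6E)-8-acetoxy-2,6-dimethylocta-2,6-dienal, via 8-hydroxygeranyl acetate 2 (not isolated)
Conditions: SeO2 (1.1 equiv), 95% EtOH, reflux
Reagents that add atoms: selenium dioxide, O=[Se]=O
Why: Riley-type allylic oxidation (ene reaction, then [2,3]-sigmatropic shift) should attack the E-methyl group of the more electron-rich distal alkene and carry alcohol 2 on to the E-enal, the 2,3-alkene being deactivated by the allylic acetate.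

Step 2
Reactants: 3 (2E,6E)-8-acetoxy-2,6-dimethylocta-2,6-dienal; 4 (E)-1-(dimethylamino)-3-(tert-butyldimethylsilyloxy)buta-1,3-diene
Product: 6 (1R,6S)-6-[(3E)-5-acetoxy-3-methylpent-3-en-1-yl]-1-methyl-4-oxocyclohex-2-ene-1-carbaldehyde, via aminosilyloxy cycloadduct 5 (not isolated)
Conditions: (salen)CrSbF6 (trivalent chromium, 5 mol %; the enantiomer of the trans-diamine-derived complex that delivers (1R,6S)-6), 4 Å MS, CH2Cl2, −40 °C; then aq. HF, MeCN, 0 °C
Reagents that add atoms: none
Why: Catalytic enantioselective Diels–Alder reaction that builds ring B: the amino-bearing diene terminus bonds to the formyl-bearing carbon (ortho rule), suprafacial addition to the E-enal places the side chain cis to the methyl group (C9/C10 relative configuration), the chiral chromium Lewis acid on the aldehyde selects the enal face (absolute configuration), and HF removes the silyl group and eliminates dimethylamine to give the enone.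

Step 3
Reactants: 7 4-bromo-2-methylbut-1-ene; 8 triphenylphosphine
Product: 9 (3-methylbut-3-en-1-yl)triphenylphosphonium bromide
Conditions: MeCN, reflux
Reagents that add atoms: none
Why: SN2 quaternisation of the phosphine by the primary homoallylic bromide.

Step 4
Reactants: 6 (1R,6S)-6-[(3E)-5-acetoxy-3-methylpent-3-en-1-yl]-1-methyl-4-oxocyclohex-2-ene-1-carbaldehyde; 9 (3-methylbut-3-en-1-yl)triphenylphosphonium bromide
Product: 11 4-methyl-4-[(1Z)-4-methylpenta-1,4-dien-1-yl]-5-[(3E)-5-acetoxy-3-methylpent-3-en-1-yl]cyclohex-2-en-1-one (ring stereocentres as in 6), via phosphorus ylide 10 (not isolated)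
Conditions: 9, NaHMDS, THF, 0 °C; then 6, −78 °C to rt
Reagents that add atoms: none
Why: Wittig olefination of the aldehyde, which is far more electrophilic than the conjugated ketone, with a salt-free non-stabilised ylide should give the Z-alkene and so supplies C2, C3 and C4.

Step 5
Reactants: 11 4-methyl-4-[(1Z)-4-methylpenta-1,4-dien-1-yl]-5-[(3E)-5-acetoxy-3-methylpent-3-en-1-yl]cyclohex-2-en-1-one
Product: 12 7-oxolabda-1,5,13E-trien-15-yl acetate (9α-H, 10β-methyl)
Conditions: (salen)CoCl (trivalent cobalt, 5 mol %), PhSiH3 (10 mol %), degassed PhH, rt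
Reagents that add atoms: none
Why: Proposed new method: the cobalt hydride formed from (salen)CoCl and PhSiH3 should transfer a hydrogen atom to the CH2 terminus of the 1,1-disubstituted alkene (giving the tertiary C4 radical and divalent cobalt), the radical should add to C5, the β-carbon of the ring B enone, and the resulting C6 α-keto radical should give its only β-hydrogen (H5) back to divalent cobalt, which regenerates the cobalt hydride and the conjugated 5-en-7-one. The closest known reaction types are the cobalt–salen hydrogen-atom-transfer cycloisomerisation of dienes (radical cyclisation ended by hydrogen return) and the iron-hydride Giese cyclisation of alkenes onto enones; new here is ending a Giese-type addition to an enone by hydrogen return instead of reduction. Ring A is closed in the 6-exo-trig mode, the Z-C1=C2 alkene holding the chain within reach of C5. No stereocentre is created: C4 carries two methyl groups, and C5 is returned to sp2 on purpose, because a chain tethered at C10 can reach a trigonal C5 only from its own face and would fix a cis ring fusion, whereas the restored enone lets H5 be delivered from the α face in step 7. The step needs hydrogen-atom transfer to the 1,1-disubstituted alkene in preference to the Z-disubstituted and the trisubstituted side-chain alkenes, which the low reactivity of internal and more substituted alkenes toward this catalyst should secure, and desaturation toward C5, which is the only hydrogen-bearing position β to the C6 radical.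

Step 6
Reactants: 12 7-oxolabda-1,5,13E-trien-15-yl acetate
Product: 14 15-hydroxylabda-5,13E-dien-7-one, via 7-oxolabda-5,13E-dien-15-yl acetate 13 (not isolated)
Conditions: H2 (3 atm), RhCl(PPh3)3 (10 mol %), PhH/EtOH, rt; then K2CO3, MeOH, rt
Reagents that add atoms: none
Why: Homogeneous hydrogenation should reduce only the cis-disubstituted C1=C2 alkene (the trisubstituted side-chain alkene and the hindered conjugated enone react far more slowly), and base-catalysed transesterification then frees the C15 alcohol so that step 7 meets no allylic ester.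

Step 7
Reactants: 14 15-hydroxylabda-5,13E-dien-7-one
Product: 15 15-hydroxy-5α-labd-13E-en-7-one (trans-fused; 5α-H, 9α-H, 10β-methyl)
Conditions: Li, NH3 (l), THF, t-BuOH (1 equiv), −78 °C; then NH4Cl
Reagents that add atoms: none
Why: Dissolving-metal (Birch-type) conjugate reduction: the C5 carbanion should be protonated axially on the α face, anti to the axial C10 methyl group, which sets the trans ring fusion, while the isolated alkene and the allylic alkoxide are inert.

Step 8
Reactants: 15 15-hydroxy-5α-labd-13E-en-7-one
Product: 17 15-hydroxylabda-8(17),13E-dien-7-one, via Mannich base 16 (not isolated)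
Conditions: (CH2O)n, N-methylanilinium trifluoroacetate, THF, reflux; product used at once
Reagents that add atoms: paraformaldehyde (as formaldehyde), C=O
Why: Mannich reaction with in situ elimination of N-methylaniline (α-methylenation) should occur at C8, because enolisation toward C6 is disfavoured next to the trans ring fusion and C6 is shielded by the C4 gem-dimethyl group.

Step 9
Reactants: 17 15-hydroxylabda-8(17),13E-dien-7-one
Product: 18 8,17-epoxy-15-hydroxylabd-13E-en-7-one
Conditions: 30% H2O2, NaOH, MeOH, 0 °C
Reagents that add atoms: hydrogen peroxide, OO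
Why: Nucleophilic (Weitz–Scheffer) epoxidation should touch only the electron-poor exocyclic enone; the configuration of the spiro carbon C8 is of no consequence because C8 becomes sp2 again in step 10.

Step 10
Reactants: 18 8,17-epoxy-15-hydroxylabd-13E-en-7-one
Product: 20 (5S,9R,10S)-labda-7,13E-diene-15,17-diol, via epoxy hydrazone 19 (not isolated)
Conditions: N2H4·H2O, AcOH (cat.), MeOH, 0 °C to rt
Reagents that add atoms: none
Why: Wharton transposition: the epoxy hydrazone should fragment with loss of N2, placing the alkene at C7=C8 and the hydroxyl group on C17 without touching C9.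

Step 11
Reactants: 20 (5S,9R,10S)-labda-7,13E-diene-15,17-diol
Product: 21 (5S,9R,10S)-labda-7,13E-diene-15,17-diyl diacetate (CNP0257931.1)
Conditions: Ac2O, pyridine, DMAP (cat.), CH2Cl2, rt
Reagents that add atoms: acetic anhydride, CC(=O)OC(C)=O
Why: DMAP-catalysed acetylation of both primary allylic alcohols should give the target.

Compound list
1 | geranyl acetate, (2E)-3,7-dimethylocta-2,6-dien-1-yl acetate | CC(=O)OC/C=C(\C)CCC=C(C)C | starting material
2 | (2E,6E)-8-hydroxy-3,7-dimethylocta-2,6-dien-1-yl acetate (8-hydroxygeranyl acetate) | CC(=O)OC/C=C(\C)CC/C=C(\C)CO | intermediate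
3 | (2E,6E)-8-acetoxy-2,6-dimethylocta-2,6-dienal | CC(=O)OC/C=C(\C)CC/C=C(\C)C=O | intermediate
4 | (E)-1-(dimethylamino)-3-(tert-butyldimethylsilyloxy)buta-1,3-diene | CN(C)/C=C/C(=C)O[Si](C)(C)C(C)(C)C | starting material
5 | 2-(dimethylamino)-4-(tert-butyldimethylsilyloxy)-1-methyl-6-[(3E)-5-acetoxy-3-methylpent-3-en-1-yl]cyclohex-3-ene-1-carbaldehyde (C1 and C6 as in 6; amino-bearing carbon not defined, lost in the same step) | CC(=O)OC/C=C(\C)CC[C@H]1CC(O[Si](C)(C)C(C)(C)C)=CC(N(C)C)[C@@]1(C=O)C | intermediate
6 | (1R,6S)-6-[(3E)-5-acetoxy-3-methylpent-3-en-1-yl]-1-methyl-4-oxocyclohex-2-ene-1-carbaldehyde (side chain cis to methyl) | CC(=O)OC/C=C(\C)CC[C@H]1CC(=O)C=C[C@@]1(C=O)C | intermediate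
7 | 4-bromo-2-methylbut-1-ene | C=C(C)CCBr | starting material
8 | triphenylphosphine | c1ccc(cc1)P(c1ccccc1)c1ccccc1 | starting material
9 | (3-methylbut-3-en-1-yl)triphenylphosphonium bromide | C=C(C)CC[P+](c1ccccc1)(c1ccccc1)c1ccccc1.[Br-] | intermediate
10 | (3-methylbut-3-en-1-ylidene)triphenylphosphorane | C=C(C)CC=P(c1ccccc1)(c1ccccc1)c1ccccc1 | intermediate
11 | 4-methyl-4-[(1Z)-4-methylpenta-1,4-dien-1-yl]-5-[(3E)-5-acetoxy-3-methylpent-3-en-1-yl]cyclohex-2-en-1-one (ring stereocentres as in 6) | CC(=O)OC/C=C(\C)CC[C@H]1CC(=O)C=C[C@@]1(/C=C\CC(C)=C)C | intermediate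
12 | 7-oxolabda-1,5,13E-trien-15-yl acetate (9α-H, 10β-methyl) | CC(=O)OC/C=C(\C)CC[C@H]1CC(=O)C=C2C(C)(C)CC=C[C@]12C | intermediate
13 | 7-oxolabda-5,13E-dien-15-yl acetate (9α-H, 10β-methyl) | CC(=O)OC/C=C(\C)CC[C@H]1CC(=O)C=C2C(C)(C)CCC[C@]12C | intermediate
14 | 15-hydroxylabda-5,13E-dien-7-one (9α-H, 10β-methyl) | OC/C=C(\C)CC[C@H]1CC(=O)C=C2C(C)(C)CCC[C@]12C | intermediate
15 | 15-hydroxy-5α-labd-13E-en-7-one (5α-H, 9α-H, 10β-methyl) | OC/C=C(\C)CC[C@H]1CC(=O)C[C@H]2C(C)(C)CCC[C@]12C | intermediate
16 | 15-hydroxy-17-(N-methylanilino)-5α-labd-13E-en-7-one (C8 not defined, lost in the same step) | OC/C=C(\C)CC[C@H]1C(CN(C)c2ccccc2)C(=O)C[C@H]3C(C)(C)CCC[C@]13C | intermediate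
17 | 15-hydroxylabda-8(17),13E-dien-7-one (5α-H, 9α-H, 10β-methyl) | OC/C=C(\C)CC[C@H]1C(=C)C(=O)C[C@H]2C(C)(C)CCC[C@]12C | intermediate
18 | 8,17-epoxy-15-hydroxylabd-13E-en-7-one (epoxide oxygen drawn α; either C8 epimer serves) | OC/C=C(\C)CC[C@H]1[C@@]2(CO2)C(=O)C[C@H]3C(C)(C)CCC[C@]13C | intermediate
19 | hydrazone of 18 (C=N geometry not defined) | OC/C=C(\C)CC[C@H]1[C@@]2(CO2)C(=NN)C[C@H]3C(C)(C)CCC[C@]13C | intermediate
20 | (5S,9R,10S)-labda-7,13E-diene-15,17-diol | OC/C=C(\C)CC[C@H]1C(CO)=CC[C@H]2C(C)(C)CCC[C@]12C | intermediate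
21 | (5S,9R,10S)-labda-7,13E-diene-15,17-diyl diacetate | CC(=O)OC/C=C(\C)CC[C@H]1C(COC(C)=O)=CC[C@H]2C(C)(C)CCC[C@]12C | target

Total step count: 11. Longest linear sequence: 10 steps (1, 2, 4, 5, 6, 7, 8, 9, 10, 11).

Steps most likely to fail

Step 5 (labelled step). Hydrogen return from C5 to divalent cobalt may be slower than isomerisation of the skipped diene or than hydrogen abstraction by the C6 radical, so that conversion stalls or a saturated cis-fused ketone builds up. The fallback uses known chemistry and sets out from 11. A reductive iron-hydride Giese cyclisation (Fe(acac)3, PhSiH3, EtOH/ethylene glycol, 60 °C) should close ring A to the cis-fused ketone 7-oxo-5β-labda-1,13E-dien-15-yl acetate F1. IBX in DMSO at 75 °C should then dehydrogenate both α,β-positions to the cross-conjugated dienone 7-oxolabda-1,5,8,13E-tetraen-15-yl acetate F2, which erases C5 and C9. Hydrogenation with RhCl(PPh3)3 and methanolysis as in step 6 should give 15-hydroxylabda-5,8,13E-trien-7-one F3. Li/NH3/t-BuOH should then reduce both enone double bonds with axial protonation at C5 and C9, and the route is rejoined at 15.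

Step 2. The β-substituted α-methyl enal may react too slowly, with poor facial discrimination, or by cycloaddition at the aldehyde carbonyl. The fallback sets out from 3. A Diels–Alder reaction with 2-(triisopropylsilyloxy)buta-1,3-diene, catalysed by a triflimide-activated proline-derived oxazaborolidine (a cationic boron Lewis acid), should give the silyl enol ether 6-[(3E)-5-acetoxy-3-methylpent-3-en-1-yl]-1-methyl-4-(triisopropylsilyloxy)cyclohex-3-ene-1-carbaldehyde F4, with the silyloxy group para to the formyl-bearing carbon. Saegusa oxidation (Pd(OAc)2 cat., O2, DMSO) should then desaturate it regiospecifically and rejoin the route at 6.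

Step 8. Enolisation toward C6, double methylenation, or isomerisation and dimerisation of the α-methylene ketone may erode the yield and the C9 centre. The fallback sets out from 15. Claisen formylation under thermodynamic control (HCO2Et, NaH, THF) should give the chelated 17-hydroxymethylene ketone 15,17-dihydroxy-5α-labda-8(17),13E-dien-7-one F5. O-alkylation (i-PrI, K2CO3, acetone) should give the isopropoxymethylene ketone F6. LiAlH4 followed by dilute acid (1,3-carbonyl transposition) should give the enal 15-hydroxylabda-7,13E-dien-17-al F7. Luche reduction (NaBH4, CeCl3, MeOH) should then rejoin the route at 20, bypassing 17 to 19.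

Further compounds
F1 | step 5 | 7-oxo-5β-labda-1,13E-dien-15-yl acetate (cis-fused) | CC(=O)OC/C=C(\C)CC[C@H]1CC(=O)C[C@@H]2C(C)(C)CC=C[C@]12C
F2 | step 5 | 7-oxolabda-1,5,8,13E-tetraen-15-yl acetate | CC(=O)OC/C=C(\C)CCC1=CC(=O)C=C2C(C)(C)CC=C[C@]12C
F3 | step 5 | 15-hydroxylabda-5,8,13E-trien-7-one | OC/C=C(\C)CCC1=CC(=O)C=C2C(C)(C)CCC[C@]12C
F4 | step 2 | 6-[(3E)-5-acetoxy-3-methylpent-3-en-1-yl]-1-methyl-4-(triisopropylsilyloxy)cyclohex-3-ene-1-carbaldehyde (stereocentres as in 6) | CC(=O)OC/C=C(\C)CC[C@H]1CC(O[Si](C(C)C)(C(C)C)C(C)C)=CC[C@@]1(C=O)C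
F5 | step 8 | 15,17-dihydroxy-5α-labda-8(17),13E-dien-7-one (chelated hydroxymethylene ketone) | OC/C=C(\C)CC[C@H]1/C(=C/O)C(=O)C[C@H]2C(C)(C)CCC[C@]12C
F6 | step 8 | 15-hydroxy-17-isopropoxy-5α-labda-8(17),13E-dien-7-one | OC/C=C(\C)CC[C@H]1/C(=C/OC(C)C)C(=O)C[C@H]2C(C)(C)CCC[C@]12C
F7 | step 8 | 15-hydroxylabda-7,13E-dien-17-al | OC/C=C(\C)CC[C@H]1C(C=O)=CC[C@H]2C(C)(C)CCC[C@]12C
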